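**Plan**
- Retrosynthesis (each cut made twice, the target being C2-symmetric): first the cyclopentane bond between the carbinol carbon and the isopropenyl-bearing carbon, back to an allenyl aldehyde. Then, in each oxane, the C2–C3 bond and the O1–C6 bond (target numbering: O1, OCH2 = C2, alkylidene carbon = C3, cyclopentyl-bearing carbon = C6), back to formaldehyde, an alkenyl bromide and an oxetane. Then the two aldol bonds, then the two alkenyl C–C bonds of a C12 (Z,Z)-dibromodienedial.
- Forward, two-directional throughout: the C12 linker with both (Z)-alkenyl bromides, then a double aldol, then two oxetanes, then both oxanes in one operation, then both cyclopentanols last.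
- Enabling feature: oxane C2 carries only O1 and C3, so the O1–C2 unit is one molecule of formaldehyde. O1 also stands 1,3 to the cyclopentanol oxygen (O1–C6–C(ring)–C(OH)), so C6 can be stored as the substituted carbon of a strained oxetane whose CH2 carbon later becomes the carbinol carbon.
- Stereochemistry: alkene geometry comes from trans-selective Negishi coupling on 1,1-dibromoalkenes and is kept through Br–Li exchange. The cyclopentane carbon bearing the oxane and oxane C6 come from an Evans syn-aldol, with C6 then inverted in the ring closure. The carbinol and isopropenyl centres come from the substrate-controlled nickel cyclization.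

Key step: step 12

Remark: formaldehyde 8 is bought as paraformaldehyde; it depolymerizes in the flask in step 5 and is cracked to the monomer just before use in step 12. Every two-fold step acts on both C2-related ends at once; where such a step builds a numbered compound into the product twice (4 in step 3, 14 in step 8, 8 in step 12), the second molecule is entered under "Reagents that add atoms".

Step 1
Reactants: 1 2,5-dimethoxytetrahydrofuran
Product: 2 butanedial (succinaldehyde)
Conditions: H2O, 90 °C; distil off MeOH, extract, distil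
Reagents that add atoms: water, O
Why: Acetal hydrolysis of the cyclic bis(methyl acetal) should release the 1,4-dialdehyde, which is used at once because it oligomerizes on standing.

Step 2
Reactants: 2 butanedial
Product: 3 1,1,6,6-tetrabromohexa-1,5-diene
Conditions: CBr4 (4.2 equiv), PPh3 (8.4 equiv), CH2Cl2, 0 °C
Reagents that add atoms: carbon tetrabromide, BrC(Br)(Br)Br
Why: Ramirez dibromo-olefination (first stage of the Corey–Fuchs sequence) should convert both aldehydes into 1,1-dibromoalkenes, the handles from which the alkenyl bromide geometry is set.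

Step 3
Reactants: 3 1,1,6,6-tetrabromohexa-1,5-diene; 4 [2-(1,3-dioxolan-2-yl)ethyl]zinc bromide (two equivalents)
Product: 5 2,2'-[(3Z,7Z)-3,8-dibromodeca-3,7-diene-1,10-diyl]bis(1,3-dioxolane)
Conditions: 4 (2.3 equiv), PdCl2(DPEphos) (5 mol %), THF, 0 → 23 °C
Reagents that add atoms: second equivalent of zinc reagent 4 (one per dibromoalkene), Br[Zn]CCC1OCCO1
Why: Two-fold Negishi coupling, one molecule of 4 per dibromoalkene: zerovalent palladium inserts selectively into the less hindered C–Br bond trans to the chain and leaves the hindered second C–Br bond alone at this temperature, so the alkyl group enters trans to the chain and bromine stays cis to it, which fixes the geometry of both future alkylidenes.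

Step 4
Reactants: 5 bis(dioxolane)
Product: 6 (4Z,8Z)-4,9-dibromododeca-4,8-dienedial
Conditions: 1 M HCl, THF, 23 °C
Reagents that add atoms: water, O
Why: Acid-catalysed acetal hydrolysis should unmask both aldehydes without touching the alkenyl bromides.

Step 5
Reactants: 7 methyl hex-5-ynoate; 8 formaldehyde (as paraformaldehyde)
Product: 10 methyl hepta-5,6-dienoate, via propargylic amine 9 (not isolated)
Conditions: (CH2O)n (2.5 equiv), CuI (0.5 equiv), dicyclohexylamine (1.8 equiv), 1,4-dioxane, reflux
Reagents that add atoms: none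
Why: Crabbé homologation: copper-mediated Mannich alkynylation gives the propargylic amine, and a 1,5-hydride shift from a cyclohexyl C–H with loss of the imine should deliver the terminal allene.

Step 6
Reactants: 10 methyl hepta-5,6-dienoate
Product: 11 hepta-5,6-dienoic acid
Conditions: LiOH·H2O (2 equiv), THF/H2O 3:1, 0 → 23 °C; then 1 M HCl to pH 3
Reagents that add atoms: lithium hydroxide, [Li+].[OH-]
Why: Ester saponification; the allene is inert to aqueous hydroxide at room temperature.

Step 7
Reactants: 11 hepta-5,6-dienoic acid; 12 (R)-4-benzyloxazolidin-2-one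
Product: 14 (R)-4-benzyl-3-(hepta-5,6-dienoyl)oxazolidin-2-one, via mixed pivalic anhydride 13 (not isolated)
Conditions: pivaloyl chloride (1.05 equiv), Et3N (2.5 equiv), THF, −20 °C; then LiCl (1.1 equiv), 12 (1.0 equiv), −20 → 23 °C
Reagents that add atoms: none
Why: N-Acylation of the oxazolidinone through the mixed pivalic anhydride (LiCl/Et3N variant) should occur at the less hindered carbonyl of the anhydride.

Step 8
Reactants: 6 (4Z,8Z)-4,9-dibromododeca-4,8-dienedial; 14 (R)-4-benzyl-3-(hepta-5,6-dienoyl)oxazolidin-2-one (two equivalents)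
Product: 16 bis(aldol) adduct (2R,3S,14S,15R), via dibutylboron enolate 15 (not isolated)
Conditions: 14 (2.4 equiv), Bu2BOTf (2.6 equiv), Et3N (3.0 equiv), CH2Cl2, −78 → 0 °C; then 6 (1.0 equiv), −78 → 0 °C; pH 7 buffer, MeOH, 30% H2O2, 0 °C
Reagents that add atoms: second equivalent of imide 14 (one per aldehyde), C=C=CCCCC(=O)N1[C@H](Cc2ccccc2)COC1=O
Why: Two-fold Evans syn-aldol reaction, one molecule of 14 per aldehyde: the (Z)-boron enolate reacts through a Zimmerman–Traxler chair on the face remote from the benzyl group and should set at each end the α-carbon as (R) and the carbinol carbon as (S), the latter deliberately opposite to what oxane C6 needs because it is inverted in step 12.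

Step 9
Reactants: 16 bis(aldol) adduct
Product: 17 (2S,3S,6Z,10Z,14S,15S)-6,11-dibromo-2,15-di(penta-3,4-dien-1-yl)hexadeca-6,10-diene-1,3,14,16-tetrol
Conditions: LiBH4 (5 equiv), MeOH (5 equiv), THF, 0 °C; aq NH4Cl
Reagents that add atoms: none
Why: Reductive cleavage of the imides by LiBH4 should give the primary alcohols and return the auxiliary without touching the stereocentres, the alkenyl bromides or the allenes.

Step 10
Reactants: 17 tetrol
Product: 18 1,16-bis(4-methylbenzenesulfonate) of 17
Conditions: TsCl (2.2 equiv), pyridine, CH2Cl2, 0 °C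
Reagents that add atoms: 4-methylbenzenesulfonyl chloride, Cc1ccc(cc1)S(=O)(=O)Cl
Why: Selective sulfonylation: the primary hydroxyl of each 1,3-diol reacts far faster with TsCl at 0 °C than the hindered secondary one.

Step 11
Reactants: 18 bis(primary tosylate)
Product: 19 2,2'-[(3Z,7Z)-3,8-dibromodeca-3,7-diene-1,10-diyl]bis[(2S,3S)-3-(penta-3,4-dien-1-yl)oxetane]
Conditions: NaH (2.5 equiv), THF, 0 → 40 °C
Reagents that add atoms: none
Why: Intramolecular Williamson etherification (4-exo-tet) by the secondary alkoxide on the primary tosylate should close each oxetane with retention at the carbinol carbon, whose C–O bond is not broken, giving the cis-2,3-disubstituted rings.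

Step 12
Reactants: 19 bis(oxetane) dibromide; 8 formaldehyde monomer (two equivalents)
Product: 22 bis(oxane) diol, via bis(alkenyllithium) 20 (not isolated), via bis(lithium alkoxide) 21 (not isolated)
Conditions: t-BuLi (4.1 equiv), Et2O, −78 °C; 8 (2.5 equiv), gas from cracked (CH2O)n, −78 → −40 °C; then BF3·OEt2 (5 equiv), −78 → 0 °C; aq NaHCO3
Reagents that add atoms: second equivalent of formaldehyde 8 (one per alkenyllithium), C=O
Why: Bromine–lithium exchange (two t-BuLi per C–Br) gives each alkenyllithium with retention of the (Z) geometry and leaves the oxetanes untouched, since oxetanes do not react with organolithiums without a Lewis acid; addition of each alkenyllithium to one molecule of monomeric formaldehyde then forges the oxane C2–C3 bond and places a lithium alkoxide where a six-membered ring can close. BF3 then binds the oxetane oxygen and the pendant oxygen opens the strained ring at its substituted carbon by SN2 displacement, which forms the O1–C6 bond; the closest known reaction types are the hydroxymethylation of alkenyllithiums with formaldehyde and the Lewis-acid-promoted intramolecular opening of oxetanes by hydroxyl groups to give cyclic ethers. Each oxane closes in the 6-exo-tet mode, whereas attack at the oxetane CH2 would need an eight-membered ring and is not expected. The new stereocentre at oxane C6 is controlled by inversion of the (S) oxetane carbon set in the aldol step and should come out (R), and the alkylidene geometry is controlled by the retentive exchange. The step needs the lithium reagents to select C–Br over the allenic C–H bonds and the oxetane, which the very fast exchange at −78 °C in Et2O and the Lewis-acid gating of the oxetane should secure, and it needs the internal oxygen to outrun bromide, which the six-membered transition state should secure. Release of the oxetane ring strain drives the closure, and the departing oxygen is set free as the primary alcohol that the next step oxidizes.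

Step 13
Reactants: 22 bis(oxane) diol
Product: 23 bis(oxane) dialdehyde
Conditions: Dess–Martin periodinane (2.6 equiv), NaHCO3, CH2Cl2, 0 → 23 °C; used crude
Reagents that add atoms: none
Why: Dess–Martin oxidation under bicarbonate buffer should give the α-branched aldehydes without epimerization or β-elimination of the oxane oxygen.

Step 14
Reactants: 23 bis(oxane) dialdehyde
Product: 24 testudinariol A
Conditions: Ni(cod)2 [bis(1,5-cyclooctadiene)nickel] (20 mol %), ZnMe2 (6 equiv), THF, 0 °C; aq NH4Cl
Reagents that add atoms: dimethylzinc, C[Zn]C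
Why: Nickel-catalysed alkylative cyclization of an allenyl aldehyde with an organozinc: oxidative cyclization of the aldehyde and the proximal allene π-bond on zerovalent nickel gives a cis-fused oxanickelacycle, and methyl transfer from zinc with reductive elimination puts the methyl on the central allene carbon, so hydroxyl and isopropenyl come out cis, while the oxanyl group on the α-carbon sits pseudo-equatorial and ends trans to the hydroxyl, which should set the carbinol carbon as (S) and the isopropenyl-bearing carbon as (R) at both ends.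

**Compound list**
1 | 2,5-dimethoxytetrahydrofuran (cis/trans mixture) | COC1CCC(OC)O1 | starting material
2 | butanedial (succinaldehyde) | O=CCCC=O | intermediate
3 | 1,1,6,6-tetrabromohexa-1,5-diene | BrC(Br)=CCCC=C(Br)Br | intermediate
4 | [2-(1,3-dioxolan-2-yl)ethyl]zinc bromide (0.5 M in THF) | Br[Zn]CCC1OCCO1 | starting material
5 | 2,2'-[(3Z,7Z)-3,8-dibromodeca-3,7-diene-1,10-diyl]bis(1,3-dioxolane) | C1COC(O1)CC/C(Br)=C/CC/C=C(Br)/CCC1OCCO1 | intermediate
6 | (4Z,8Z)-4,9-dibromododeca-4,8-dienedial | O=CCC/C(Br)=C/CC/C=C(Br)/CCC=O | intermediate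
7 | methyl hex-5-ynoate | COC(=O)CCCC#C | starting material
8 | formaldehyde (supplied as paraformaldehyde) | C=O | starting material
9 | methyl 7-(dicyclohexylamino)hept-5-ynoate (not isolated) | COC(=O)CCCC#CCN(C1CCCCC1)C1CCCCC1 | intermediate
10 | methyl hepta-5,6-dienoate | COC(=O)CCCC=C=C | intermediate
11 | hepta-5,6-dienoic acid | OC(=O)CCCC=C=C | intermediate
12 | (R)-4-benzyloxazolidin-2-one | O=C1N[C@H](Cc2ccccc2)CO1 | starting material
13 | hepta-5,6-dienoic pivalic anhydride (not isolated) | C=C=CCCCC(=O)OC(=O)C(C)(C)C | intermediate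
14 | (R)-4-benzyl-3-(hepta-5,6-dienoyl)oxazolidin-2-one | C=C=CCCCC(=O)N1[C@H](Cc2ccccc2)COC1=O | intermediate
15 | (Z)-dibutylboron enolate of 14 (not isolated) | C=C=CCC/C=C(\OB(CCCC)CCCC)N1[C@H](Cc2ccccc2)COC1=O | intermediate
16 | (4R,4'R)-3,3'-[(2R,3S,6Z,10Z,14S,15R)-6,11-dibromo-3,14-dihydroxy-2,15-di(penta-3,4-dien-1-yl)hexadeca-6,10-dienedioyl]bis(4-benzyloxazolidin-2-one) | O=C1OC[C@@H](Cc2ccccc2)N1C(=O)[C@H](CCC=C=C)[C@@H](O)CC/C(Br)=C/CC/C=C(Br)/CC[C@H](O)[C@@H](CCC=C=C)C(=O)N1[C@H](Cc2ccccc2)COC1=O | intermediate
17 | (2S,3S,6Z,10Z,14S,15S)-6,11-dibromo-2,15-di(penta-3,4-dien-1-yl)hexadeca-6,10-diene-1,3,14,16-tetrol | OC[C@H](CCC=C=C)[C@@H](O)CC/C(Br)=C/CC/C=C(Br)/CC[C@H](O)[C@@H](CCC=C=C)CO | intermediate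
18 | 1,16-bis(4-methylbenzenesulfonate) of tetrol 17 | Cc1ccc(cc1)S(=O)(=O)OC[C@H](CCC=C=C)[C@@H](O)CC/C(Br)=C/CC/C=C(Br)/CC[C@H](O)[C@@H](CCC=C=C)COS(=O)(=O)c1ccc(C)cc1 | intermediate
19 | 2,2'-[(3Z,7Z)-3,8-dibromodeca-3,7-diene-1,10-diyl]bis[(2S,3S)-3-(penta-3,4-dien-1-yl)oxetane] (cis-2,3-disubstituted oxetanes) | C=C=CCC[C@H]1CO[C@H]1CC/C(Br)=C/CC/C=C(Br)/CC[C@@H]1OC[C@@H]1CCC=C=C | intermediate
20 | bis(alkenyllithium): 19 with both Br replaced by Li, geometry retained (not isolated) | C=C=CCC[C@H]1CO[C@H]1CC/C([Li])=C/CC/C=C([Li])/CC[C@@H]1OC[C@@H]1CCC=C=C | intermediate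
21 | bis(lithium alkoxide): 19 with both Br replaced by CH2OLi, (Z,Z) (not isolated) | C=C=CCC[C@H]1CO[C@H]1CC/C(CO[Li])=C/CC/C=C(CO[Li])/CC[C@@H]1OC[C@@H]1CCC=C=C | intermediate
22 | bis(oxane) diol: two (2S)-2-[(2R,5Z)-oxan-2-yl]hepta-5,6-dien-1-ol units whose oxane C5 atoms are joined by a (Z,Z) =CH–CH2–CH2–CH= bridge | C=C=CCC[C@H]([C@H]2CC/C(=C/CC/C=C3/CC[C@H]([C@H](CO)CCC=C=C)OC3)CO2)CO | intermediate
23 | bis(oxane) dialdehyde: the (2R)-2-[(2R,5Z)-oxan-2-yl]hepta-5,6-dienal analogue of 22 (same spatial arrangement) | C=C=CCC[C@H]([C@H]2CC/C(=C/CC/C=C3/CC[C@H]([C@H](C=O)CCC=C=C)OC3)CO2)C=O | intermediate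
24 | testudinariol A | C=C(C)[C@H]1CC[C@H]([C@H]2CC/C(=C/CC/C=C3/CC[C@H]([C@H]4CC[C@H](C(=C)C)[C@@H]4O)OC3)CO2)[C@H]1O | target

Total step count: 14. Longest linear sequence: 11 steps (steps 1–4, then 8–14).

**Steps most likely to fail**

Step 12. Three processes may interfere: deprotonation of an allenic C–H bond by the lithium reagents; opening of the BF3-activated oxetane at its CH2 by bromide or fluoride before the boron-bound alkoxide closes the ring; and Prins-type reaction of excess formaldehyde with the allenes under BF3. The fallback replaces the Lewis-acid, strain-release closure by a purely anionic displacement of a sulfonate. It sets out from tetrol 17 and returns at diol 22. The primary hydroxyls would be silylated (TBSCl, imidazole, CH2Cl2, 0 °C) to the bis(TBS ether) F1, and the secondary hydroxyls sulfonylated (Ts2O, pyridine, DMAP, CH2Cl2) to the bis(secondary tosylate) F2. Exchange with t-BuLi in Et2O at −78 °C would give the bis(alkenyllithium) F3, and formaldehyde 8 the bis(lithium alkoxide) F4. Warming to 23 °C after adding HMPA would give the bis(oxane) bis(TBS ether) F5 by 6-exo-tet displacement of tosylate with the same inversion at the carbinol carbon. TBAF in THF would then return diol 22.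

Step 14. The two-fold cyclization may suffer from poor facial selectivity at the α-branched aldehyde, from direct methyl addition of the zinc reagent to the aldehyde, or from α-epimerization before ring closure. The fallback builds the ring through an allylcopper instead of a nickelacycle and brings in the methyl group afterwards. It sets out from dialdehyde 23 and returns at 24. Copper-catalysed borylative cyclization (CuCl, NaOt-Bu, PPh3, B2pin2, THF, 23 °C; aqueous work-up) would add boron to the central allene carbon and let the resulting allylcopper attack the aldehyde through a cis-fused cyclic transition state, giving the bis(alkenylboronate) diol F6. Suzuki–Miyaura methylation (MeI, Pd(PPh3)4, K2CO3, DMF/H2O, 60 °C) would then give 24.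

Step 3. With four C–Br bonds in one substrate, the trans-selectivity of oxidative addition may erode, the second bromide may couple as well, or the alkenylpalladium may isomerize. The fallback takes the alkene geometry from a stabilized Wittig reaction instead of a catalyst-controlled selection. It sets out from butanedial 2 and returns at dialdehyde 6. Two-fold Wittig reaction with ethyl 2-bromo-2-(triphenylphosphoranylidene)acetate (CH2Cl2, 23 °C) would give diethyl (2Z,6Z)-2,7-dibromoocta-2,6-dienedioate F7, with bromine cis to the chain. DIBAL-H (CH2Cl2, −78 → 0 °C) would give the bis(allylic alcohol) F8, and CBr4/PPh3 the bis(allylic bromide) F9. Alkylation with the lithium enolate of ethyl acetate (LDA, THF, −78 °C) would give the chain-extended diester F10, and DIBAL-H (one equivalent per ester, toluene, −78 °C) would give dialdehyde 6.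

**Further compounds**
F1 | step 12 | 1,16-bis(tert-butyldimethylsilyl) ether of tetrol 17 | CC(C)(C)[Si](C)(C)OC[C@H](CCC=C=C)[C@@H](O)CC/C(Br)=C/CC/C=C(Br)/CC[C@H](O)[C@@H](CCC=C=C)CO[Si](C)(C)C(C)(C)C
F2 | step 12 | 3,14-bis(4-methylbenzenesulfonate) of F1 | CC(C)(C)[Si](C)(C)OC[C@H](CCC=C=C)[C@@H](OS(=O)(=O)c1ccc(C)cc1)CC/C(Br)=C/CC/C=C(Br)/CC[C@H](OS(=O)(=O)c1ccc(C)cc1)[C@@H](CCC=C=C)CO[Si](C)(C)C(C)(C)C
F3 | step 12 | bis(alkenyllithium) from F2 (both Br replaced by Li) | CC(C)(C)[Si](C)(C)OC[C@H](CCC=C=C)[C@@H](OS(=O)(=O)c1ccc(C)cc1)CC/C([Li])=C/CC/C=C([Li])/CC[C@H](OS(=O)(=O)c1ccc(C)cc1)[C@@H](CCC=C=C)CO[Si](C)(C)C(C)(C)C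
F4 | step 12 | bis(lithium alkoxide) from F3 (both Li replaced by CH2OLi) | CC(C)(C)[Si](C)(C)OC[C@H](CCC=C=C)[C@@H](OS(=O)(=O)c1ccc(C)cc1)CC/C(CO[Li])=C/CC/C=C(CO[Li])/CC[C@H](OS(=O)(=O)c1ccc(C)cc1)[C@@H](CCC=C=C)CO[Si](C)(C)C(C)(C)C
F5 | step 12 | bis(tert-butyldimethylsilyl) ether of diol 22 | C=C=CCC[C@H]([C@H]2CC/C(=C/CC/C=C3/CC[C@H]([C@H](CO[Si](C)(C)C(C)(C)C)CCC=C=C)OC3)CO2)CO[Si](C)(C)C(C)(C)C
F6 | step 14 | bis(alkenylboronate) diol: 24 with each isopropenyl methyl replaced by a pinacolatoboryl group | C=C(B1OC(C)(C)C(C)(C)O1)[C@H]1CC[C@H]([C@H]2CC/C(=C/CC/C=C3/CC[C@H]([C@H]4CC[C@H](C(=C)B5OC(C)(C)C(C)(C)O5)[C@@H]4O)OC3)CO2)[C@H]1O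
F7 | step 3 | diethyl (2Z,6Z)-2,7-dibromoocta-2,6-dienedioate | CCOC(=O)/C(Br)=C/CC/C=C(Br)/C(=O)OCC
F8 | step 3 | (2Z,6Z)-2,7-dibromoocta-2,6-diene-1,8-diol | OC/C(Br)=C/CC/C=C(Br)/CO
F9 | step 3 | (2Z,6Z)-1,2,7,8-tetrabromoocta-2,6-diene | BrC/C(Br)=C/CC/C=C(Br)/CBr
F10 | step 3 | diethyl (4Z,8Z)-4,9-dibromododeca-4,8-dienedioate | CCOC(=O)CC/C(Br)=C/CC/C=C(Br)/CCC(=O)OCC
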